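Count the partner before you count the products, the chair told the meeting on this flask, whose charges, earlier runs and questions were laid out as follows.

| flask | starting material | partner | remark | time |
|---|---|---|---|---|
| summer | 0.40 M | 0.55 equiv | run made earlier |  |
| spring | 0.40 M | 2.2 equiv | run made earlier |  |
| dawn | 0.60 M | 1.1 equiv | run made earlier |  |
| flask | 0.40 M | 1.10 equiv |  | 50 min |

| run | time / min | starting material / % | first product / % |
|---|---|---|---|
| summer | 2.50 | 57.4 | 30.3 |
| summer | 6.00 | 58.1 | 33.9 |
| summer | 12.0 | 54.6 | 32.8 |
| summer | 30.0 | 52.7 | 30.7 |
| spring | 2.50 | 9.0 | 27.9 |
| spring | 6.00 | 8.9 | 25.9 |
| spring | 12.0 | 7.2 | 24.5 |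
| spring | 30.0 | 5.1 | 22.6 |
| dawn | 2.50 | 31.6 | 40.1 |
| dawn | 6.00 | 28.1 | 39.3 |
| dawn | 12.0 | 26.9 | 38.9 |
| dawn | 30.0 | 22.5 | 38.2 |

(readings scatter by 1 percentage point)

1. amount of starting material at 50 min, in percent of the starting material charged
2. amount of first product at 50 min, in percent of the starting material charged
3. amount of bis adduct at 50 min, in percent of the starting material charged
4. amount of tris adduct at 50 min, in percent of the starting material charged



The balance chemist took the dawn run, which has the flask's equivalents but 0.60 M of starting material against the flask's 0.40 M, and reported from its last reading a load of 1.83, down from 2.47 at 2.50 min. She called this the partner load, meaning the equivalents of partner charged less the first product, which holds one each, divided by the share of material that is neither starting material nor first product. She argued that partner lost elsewhere puts the true figure below this one, and since bis adduct holds two partners and tris adduct 3, a rest made of those two needs a load of at least two, while this dawn reading lies below that.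

The forecast was then entered: 22% starting material, 38% first product, 30% bis adduct and 10% tris adduct, its author noting that the “late balances overshoot the partner charged”. The balance chemist answered that these adducts claim 0.900 equivalents of partner where 0.720 remain beyond the first product, a load of 1.80, so by her own reckoning at least 8 percentage points of the rest must hold fewer than two partners.

The flask gives 22.3% starting material, 39.0% first product, 2.81% bis adduct and 4.00% tris adduct, a load of 1.83, close to the figure read on the dawn run.

    partner → decomposed reagent (k = 0.100 min⁻¹)
    partner + bis adduct → tris adduct (k = 6.60 M⁻¹ min⁻¹)
    starting material + partner → first product (k = 4.10 M⁻¹ min⁻¹)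
    tris adduct ⇌ isomer of the product (K = 1.90, k = 0.0680 min⁻¹)
    starting material + bis adduct → side product (k = 0.320 M⁻¹ min⁻¹)
    partner + first product → bis adduct (k = 3.60 M⁻¹ min⁻¹)

At 50.0 min in the flask the pseudo-first-order half-life of bis adduct by its step with starting material, taken at the [starting material] of that moment, is 24 min, shorter than the 50 min of the run. In the flask that step has half its turnover up to that time behind it by 13.4 min, and at 50.0 min its side product, which counts as two in the percentages and so holds one partner per unit counted, stands at 24.4%.

On the neighbour with 1.90 equiv of partner, the load from its starting material and first product is 2.51, higher than the figure read on the dawn run, which asks for 32 points of three-partner material if no partner were lost elsewhere and the rest were otherwise bis adduct. That neighbour holds 12.8% tris adduct and 23.9% isomer of the product at 50.0 min.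

The data come from a simulation for an exercise; the scatter is artificial.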